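**Retrosynthetic overview**
1. 16 ⇒ hexabenzyl ether 15 by global hydrogenolysis. 15 ⇒ meso tetrahydrofuran-3,4-bis(Weinreb amide) 11 plus two aryllithium 14, so both aroyl groups arrive in one double Weinreb ketone synthesis.
2. 11 ⇒ 1,4-diaryl-1,4-diol 8. Ring B (the tetrahydrofuran) is formed second and kept, by SN1 cyclodehydration. C2 and C5 are then settled thermodynamically.
3. 8 ⇒ lactone 7. Ring A (a γ-butyrolactone template) is formed first and later opened by aminolysis.
4. 7 ⇒ lactone enolate 6 + aldehyde 2. This intermolecular aldol makes the key C4–C5 bond anti to the C3 substituent; trans on ring A equals 3,4-cis on ring B.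
5. 4 ⇒ succinic anhydride 1 + aldehyde 2. The C2–C3 bond comes from an aldol–lactonisation.

Assumption: (2R,3R,4S,5S) on this symmetric skeleton is a meso compound (mirror plane through O1 and the C3–C4 midpoint; 2,3-trans, 3,4-cis, 4,5-trans), so no enantiomer exists to select, only relative configuration is controlled, and chiral intermediates are racemates drawn as one enantiomer.

Atom labels C2–C5 are those of the final tetrahydrofuran throughout.

**Step 1**
Reactants: 1 succinic anhydride; 2 4-(benzyloxy)benzaldehyde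
Product: 4 rac-(2R,3R)-2-[4-(benzyloxy)phenyl]-5-oxotetrahydrofuran-3-carboxylic acid (trans), via anhydride aldolate 3 (not isolated)
Conditions: ZnCl2 (2.2 equiv), Et3N (3 equiv), CH2Cl2, 0 °C → rt, 20 h; 2 M HCl; NaHCO3 extraction, re-acidification; recrystallisation (EtOAc/heptane)
Reagents that add atoms: none
Why: In this Perkin–Fittig-type aldol–lactonisation the zinc enolate of 1 adds to 2 and the alkoxide of 3 opens the anhydride to ring A, whose more stable C2/C3-trans isomer predominates and is obtained pure by crystallisation.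

**Step 2**
Reactants: 4 trans-paraconic acid
Product: 5 rac-(2R,3R)-2-[4-(benzyloxy)phenyl]-N-methoxy-N-methyl-5-oxotetrahydrofuran-3-carboxamide
Conditions: MeNHOMe·HCl (1.3 equiv), EDC·HCl (1.3 equiv), N-methylmorpholine (1.4 equiv), CH2Cl2, −10 °C → rt
Reagents that add atoms: N,O-dimethylhydroxylamine hydrochloride, CNOC.Cl
Why: This carbodiimide amide coupling (Weinreb amide formation) uses only a weak base and touches no stereocentre, and the tertiary amide makes C3–H much less acidic than the lactone CH2, which prepares the selective enolisation of step 3.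

**Step 3** (key step)
Reactants: 5 Weinreb amide lactone; 2 4-(benzyloxy)benzaldehyde
Product: 7 rac-(2R,3R,4S)-2-[4-(benzyloxy)phenyl]-4-{[4-(benzyloxy)phenyl](hydroxy)methyl}-N-methoxy-N-methyl-5-oxotetrahydrofuran-3-carboxamide (both carbinol epimers), via lithium enolate 6 (not isolated)
Conditions: LiN(SiMe3)2 (1.1 equiv), THF, −78 °C, 45 min; then 2 (1.2 equiv), −78 °C, 2 h; AcOH/THF quench at −78 °C
Reagents that add atoms: none
Why: In this intermolecular aldol addition of a lactone enolate the aldehyde reaches C4 anti to the adjacent C3 carboxamide, which sets C3/C4 trans on ring A (3,4-cis on ring B), while the C5 carbinol epimer mixture does not matter because C5 is re-set in steps 5 and 6.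

**Step 4**
Reactants: 7 aldol lactone
Product: 8 rac-2,3-bis{[4-(benzyloxy)phenyl](hydroxy)methyl}-N1,N4-dimethoxy-N1,N4-dimethylbutanediamide (C2, C3, C4 as in 7; both C5 epimers)
Conditions: AlMe3 (4 equiv), MeNHOMe·HCl (4 equiv), CH2Cl2, 0 °C → rt; aq. potassium sodium tartrate; crude product used at once
Reagents that add atoms: N,O-dimethylhydroxylamine hydrochloride, CNOC.Cl
Why: Weinreb aminolysis with the aluminium amide made in the flask cleaves the acyl–oxygen bond of ring A, so the C2–O bond and all stereocentres are retained and the free β-hydroxyl is tolerated.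

**Step 5**
Reactants: 8 diol bis(Weinreb amide)
Product: 10 2,5-bis[4-(benzyloxy)phenyl]-N3,N4-dimethoxy-N3,N4-dimethyltetrahydrofuran-3,4-dicarboxamide (2,3-trans/3,4-cis; epimers at C5), via benzylic monomesylate 9 (not isolated)
Conditions: MsCl (1.2 equiv), Et3N (4 equiv), CH2Cl2, −20 → 0 °C
Reagents that add atoms: none
Why: In this SN1 cyclodehydration whichever benzylic OH is sulfonylated ionises to a p-benzyloxybenzyl cation and the other OH closes ring B with the new aryl-bearing centre trans to its neighbour, while the centre that keeps its C–O bond retains configuration, so a minor C5 epimer remains; amide α-hydrogens are too weakly acidic for E1cB with Et3N.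

**Step 6**
Reactants: 10 tetrahydrofuran bis(Weinreb amide), C5 epimer mixture
Product: 11 meso-(2R,3R,4S,5S)-2,5-bis[4-(benzyloxy)phenyl]-N3,N4-dimethoxy-N3,N4-dimethyltetrahydrofuran-3,4-dicarboxamide
Conditions: TfOH (10 mol %), CH2Cl2, 0 °C → rt, followed by 1H NMR; Et3N quench; crystallisation
Reagents that add atoms: none
Why: In this acid-catalysed thermodynamic epimerisation, reversible heterolysis of the p-alkoxybenzylic C–O bonds inverts only C2 and C5, while the amide α-carbons C3/C4 stay cis, so the mixture drains to the most stable isomer with both aryl groups trans to their neighbours.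

**Step 7**
Reactants: 12 4-bromoresorcinol
Product: 13 1-bromo-2,4-bis(benzyloxy)benzene
Conditions: BnBr (2.3 equiv), K2CO3 (3 equiv), DMF, 60 °C
Reagents that add atoms: benzyl bromide, BrCc1ccccc1
Why: This is a double Williamson ether synthesis on two acidic phenols and creates no stereocentre.

**Step 8**
Reactants: 11 meso bis(Weinreb amide); 13 1-bromo-2,4-bis(benzyloxy)benzene
Product: 15 meso-(2R,3R,4S,5S)-{2,5-bis[4-(benzyloxy)phenyl]tetrahydrofuran-3,4-diyl}bis{[2,4-bis(benzyloxy)phenyl]methanone}, via aryllithium 14 (not isolated)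
Conditions: 13 (2.6 equiv), n-BuLi (2.5 equiv), THF, −78 °C, 30 min; then 11, −78 → −40 °C; AcOH/THF quench at −78 °C
Reagents that add atoms: none
Why: After bromine–lithium exchange, the double Weinreb ketone synthesis passes through chelated tetrahedral intermediates that stop over-addition and release the epimerisable ketones only at the cold, weakly acidic quench, so C3/C4 stay cis.

**Step 9**
Reactants: 15 hexabenzyl ether
Product: 16 meso-(2R,3R,4S,5S)-[2,5-bis(4-hydroxyphenyl)tetrahydrofuran-3,4-diyl]bis[(2,4-dihydroxyphenyl)methanone] (target)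
Conditions: H2 (1 atm), 10% Pd/C, THF/MeOH 1:1, rt, stopped at full conversion
Reagents that add atoms: none
Why: Neutral catalytic hydrogenolysis cleaves the six aryl benzyl ethers faster than the ring ether or the electron-rich aryl ketones, and it avoids acid (Paal–Knorr furan formation, ring B ionisation) and base (C3/C4 epimerisation, retro-oxa-Michael), so no stereocentre is touched.

**Compound list**
1 | succinic anhydride | O=C1CCC(=O)O1 | starting material
2 | 4-(benzyloxy)benzaldehyde | O=Cc1ccc(OCc2ccccc2)cc1 | starting material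
3 | rac-syn-3-{[4-(benzyloxy)phenyl](hydroxy)methyl}dihydrofuran-2,5-dione, present as zinc alkoxide, drawn as the alcohol (not isolated) | O=C1OC(=O)C[C@@H]1[C@@H](O)c1ccc(OCc2ccccc2)cc1 | intermediate
4 | rac-(2R,3R)-2-[4-(benzyloxy)phenyl]-5-oxotetrahydrofuran-3-carboxylic acid | OC(=O)[C@@H]1CC(=O)O[C@H]1c1ccc(OCc2ccccc2)cc1 | intermediate
5 | rac-(2R,3R)-2-[4-(benzyloxy)phenyl]-N-methoxy-N-methyl-5-oxotetrahydrofuran-3-carboxamide | CON(C)C(=O)[C@@H]1CC(=O)O[C@H]1c1ccc(OCc2ccccc2)cc1 | intermediate
6 | lithium enolate of 5 (not isolated) | [Li+].CON(C)C(=O)[C@@H]1C=C([O-])O[C@H]1c1ccc(OCc2ccccc2)cc1 | intermediate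
7 | rac-(2R,3R,4S) aldol lactone, 2,3-trans, 3,4-trans, carbinol centre as epimer mixture | CON(C)C(=O)[C@@H]1[C@@H](C(O)c2ccc(OCc3ccccc3)cc2)C(=O)O[C@H]1c1ccc(OCc2ccccc2)cc1 | intermediate
8 | rac diol bis(Weinreb amide), C5 carbinol as epimer mixture | CON(C)C(=O)[C@@H]([C@@H](O)c1ccc(OCc2ccccc2)cc1)[C@H](C(=O)N(C)OC)C(O)c1ccc(OCc2ccccc2)cc1 | intermediate
9 | benzylic monomesylate of 8, drawn at C5, either OH reacts (not isolated) | CON(C)C(=O)[C@@H]([C@@H](O)c1ccc(OCc2ccccc2)cc1)[C@H](C(=O)N(C)OC)C(OS(C)(=O)=O)c1ccc(OCc2ccccc2)cc1 | intermediate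
10 | tetrahydrofuran bis(Weinreb amide), 2,3-trans, 3,4-cis, C5 epimer mixture | CON(C)C(=O)[C@@H]1[C@H](C(=O)N(C)OC)C(c2ccc(OCc3ccccc3)cc2)O[C@H]1c1ccc(OCc2ccccc2)cc1 | intermediate
11 | meso-(2R,3R,4S,5S) tetrahydrofuran bis(Weinreb amide) | CON(C)C(=O)[C@@H]1[C@H](C(=O)N(C)OC)[C@@H](c2ccc(OCc3ccccc3)cc2)O[C@H]1c1ccc(OCc2ccccc2)cc1 | intermediate
12 | 4-bromoresorcinol | Oc1ccc(Br)c(O)c1 | starting material
13 | 1-bromo-2,4-bis(benzyloxy)benzene | Brc1ccc(OCc2ccccc2)cc1OCc1ccccc1 | intermediate
14 | 2,4-bis(benzyloxy)phenyllithium (not isolated) | [Li]c1ccc(OCc2ccccc2)cc1OCc1ccccc1 | intermediate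
15 | meso-(2R,3R,4S,5S) hexabenzyl ether of the target | O=C(c1ccc(OCc2ccccc2)cc1OCc1ccccc1)[C@@H]1[C@H](C(=O)c2ccc(OCc3ccccc3)cc2OCc2ccccc2)[C@@H](c2ccc(OCc3ccccc3)cc2)O[C@H]1c1ccc(OCc2ccccc2)cc1 | intermediate
16 | CNP0237262.1, meso-(2R,3R,4S,5S) | O=C(c1ccc(O)cc1O)[C@@H]1[C@H](C(=O)c2ccc(O)cc2O)[C@@H](c2ccc(O)cc2)O[C@H]1c1ccc(O)cc1 | target

Total step count: 9. Longest linear sequence: 8 steps (1, 2, 3, 4, 5, 6, 8, 9).

**Three steps most likely to fail**

Step 3. The risks are competing removal of C3–H followed by E1cB opening of ring A, and retro-aldol. The fallback sets out from 4 and comes back at 7. Acid 4 is treated with 2.2 equiv LiN(SiMe3)2 in THF at −78 °C to give the dilithium carboxylate enolate F1. Its carboxylate charge blocks deprotonation at C3. Aldol addition to 2, again anti to the C3 substituent, gives the hydroxy lactone acid F2. Its trans geometry prevents bis-lactone formation. Coupling with MeNHOMe·HCl, EDC·HCl and N-methylmorpholine then converts it into 7.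

Step 5. The risks are relactonisation of 8 and capture of the cation by an amide oxygen, both of which return 7. The fallback sets out from 8 and comes back at 11, bypassing 10 and step 6. Crude 8 is silylated at once with TMSCl and imidazole in CH2Cl2 to the bis(trimethylsilyl) ether F3, which has no free OH left to lactonise. TMSOTf (20 mol %) in CH2Cl2 at −78 → 0 °C ionises one benzylic silyl ether without water, and the other silyl ether oxygen closes ring B. The closure is reversible, so the thermodynamic meso isomer 11 forms directly.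

Step 8. The risks are slow second addition to the crowded cis-diamide, and deprotonation at C3/C4 with epimerisation or ring opening. The fallback sets out from 11 and comes back at 15. Reduction with i-Bu2AlH (2.5 equiv) in THF at −78 °C gives the cis-dialdehyde F4, which is used crude and cold. It is added slowly to excess 14 at −78 °C to give the bis(aryl carbinol) F5 as a carbinol epimer mixture. Any lactol that forms is resubmitted to 14. Dess–Martin periodinane buffered with NaHCO3 in CH2Cl2 oxidises both carbinols under near-neutral conditions to 15.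

**Further compounds**
F1 | step 3 | dilithium carboxylate enolate of 4 | [Li+].[Li+].[O-]C(=O)[C@@H]1C=C([O-])O[C@H]1c1ccc(OCc2ccccc2)cc1
F2 | step 3 | rac-(2R,3R,4S)-2-[4-(benzyloxy)phenyl]-4-{[4-(benzyloxy)phenyl](hydroxy)methyl}-5-oxotetrahydrofuran-3-carboxylic acid, carbinol epimers | OC(=O)[C@@H]1[C@@H](C(O)c2ccc(OCc3ccccc3)cc2)C(=O)O[C@H]1c1ccc(OCc2ccccc2)cc1
F3 | step 5 | bis(trimethylsilyl) ether of 8 | CON(C)C(=O)[C@@H]([C@@H](O[Si](C)(C)C)c1ccc(OCc2ccccc2)cc1)[C@H](C(=O)N(C)OC)C(O[Si](C)(C)C)c1ccc(OCc2ccccc2)cc1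
F4 | step 8 | meso-(2R,3R,4S,5S)-2,5-bis[4-(benzyloxy)phenyl]tetrahydrofuran-3,4-dicarbaldehyde | O=C[C@@H]1[C@H](C=O)[C@@H](c2ccc(OCc3ccccc3)cc2)O[C@H]1c1ccc(OCc2ccccc2)cc1
F5 | step 8 | {2,5-bis[4-(benzyloxy)phenyl]tetrahydrofuran-3,4-diyl}bis{[2,4-bis(benzyloxy)phenyl]methanol}, ring centres as in 11, carbinol epimers | OC(c1ccc(OCc2ccccc2)cc1OCc1ccccc1)[C@@H]1[C@H](C(O)c2ccc(OCc3ccccc3)cc2OCc2ccccc2)[C@@H](c2ccc(OCc3ccccc3)cc2)O[C@H]1c1ccc(OCc2ccccc2)cc1
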